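## The problem

Isocryptomerin (17) is two flavones joined only through oxygen. Unit 1 is 5-hydroxy-7-methoxy-2-(4-hydroxyphenyl)chromen-4-one (unprimed chromone atoms). Unit 2 is a 5,7-dihydroxyflavone (double-primed chromone, triple-primed B ring). The oxygen on C6 of unit 1 is bonded to C4''' of unit 2.

- There is no stereocenter, so nothing has to be set or relayed. The difficulties are regiochemical and chemoselective.
- Ring A of unit 1 carries three neighbouring oxygens in three different states: free 5-OH, 6-O-aryl and 7-OMe. The ether oxygen is flanked on both sides, so the diaryl ether is hindered and is best made early, on a simple ring.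
- Four phenols must end free while the 7-methyl ether stays. Only the 5-oxygen, peri to the C4 carbonyl, can be told apart from the 7-oxygen, by chelation.
- The intermediates of a flavone route are fragile. Aryl esters and 1,3-diketones do not tolerate aqueous base, benzyl ethers on a phloroglucinol ring do not tolerate hot strong acid, and the free polyphenol is oxidation-prone and must be released last.
- The enabling feature is that C2–C3 and C2''–C3'' each join a former methyl-ketone carbon to a former aroyl carbon. The central 4-aryloxybenzoyl fragment holds the acetyl-bearing ring A at its ether end and the future C2'' as a carboxyl carbon at the other end. One bis(aryl ester) can therefore deliver both flavone skeletons by two oxygen-to-carbon acyl shifts.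

## Retrosynthesis

**17 from 16.** The last cut removes three O-benzyl bonds and the O–CH3 bond at C5. Benzyl on the three phenols and methyl on O5 are chosen because one Lewis acid removes all four, the methyl only through chelation to the C4 carbonyl. Methyl ethers throughout would not let the 7-OMe be kept. The forward step must leave the 7-OMe and the diaryl ether untouched.

**16 from 15.** Both pyranones are opened at O1–C2 and O1''–C2'', giving the bis(1,3-diketone) 15 with one free phenol per half. This is preferred over oxidative closure of chalcones, which would need an extra oxidation state change on each half. Ring A of 15 has a single free hydroxyl, so unit 1 can close in one sense only.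

**15 from 14.** C2–C3 and C2''–C3'' are cut together, with each aroyl group returned to the phenolic oxygen beside the acetyl group. This gives the bis(aryl ester) 14. An intermolecular Claisen condensation would have to distinguish two acetyl groups and two esters. In 14 each enolate has its own ester held ortho to it. The forward reaction needs only excess base and must avoid ester hydrolysis.

**14 from 11 and 13.** The ester C–O bond to the phloroglucinol ring is cut, giving acid 11 and phenol 13. Phenol 13 is the twofold O-benzylation product of phloroacetophenone 12, whose third hydroxyl is protected by its hydrogen bond to the ketone.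

**11 from 10, and 10 from 8 and 9.** The acid 11 is unmasked from allyl ester 10. The ring A aryl ester of 10 is cut to phenol 8 and 4-(benzyloxy)benzoic acid 9. The carboxyl protecting group has three requirements:
- it must survive the Lewis-acidic acetylation that makes 8, which rules out a tert-butyl ester;
- it must come off without hydrolysis in the presence of an aryl ester, which rules out a methyl ester;
- it must not require hydrogenolysis, which rules out a benzyl ester.

An allyl ester meets all three.

**8 from 6.** The aryl–acetyl C–C bond is cut. Phenol 6 is symmetric about the axis through its two para oxygens, so the two positions ortho to the hydroxyl are identical. Each is activated by the hydroxyl and both methoxy groups, so a Friedel–Crafts acetylation has one possible outcome.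

**6 from 4, 4 from 3 and 2, 2 from 1.** The phenol oxygen of 6 is traced to the formyl group of aldehyde 4 by a Baeyer–Villiger (Dakin-type) oxidation. The diaryl ether of 4 is cut on the benzoate side, giving syringaldehyde 3 as the phenoxide and allyl 4-fluorobenzoate 2 as the SNAr acceptor. The ester para to fluorine activates the fluoride, and 3 already has the 2,6-dimethoxy pattern and a para carbon that becomes oxygen. Ester 2 comes from 4-fluorobenzoyl chloride 1.

## Roads not taken

**Alternative 1: thermal chromone synthesis on unprotected phloroglucinol.**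
- **Cut and key step:** The cut is through C4a''–C4'' and O1''–C2'' of unit 2. Phloroglucinol A1 would be heated, neat or under microwave irradiation, with the β-ketoester A2, which already contains the finished, protected unit 1. This Mentzer-type condensation would give 4'-O-benzyl-5-O-methylisocryptomerin A3.
- **Merits:** A1 is symmetric and needs no protection, so there is no regiochemical question. A3 carries only one benzyl group and the 5-methoxy group to remove. In protecting-group economy this road is better than the chosen one, which must benzylate 12 twice and cleave those ethers again.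
- **Weak points:** A2 can only be made after unit 1 has been built by an acyl-shift sequence of its own, followed by a further Claisen step. The condensation runs far above 200 °C, where β-ketoesters self-condense and decarboxylate. The most advanced intermediate of the route would meet its harshest conditions.
- **Comparison:** The chosen plan forms both C–C bonds in one operation below 100 °C and has fewer operations between the diaryl ether and the biflavone skeleton. That is what it sets against the saved benzyl groups.

**Alternative 2: building the para-phenylene ring on oxygen.**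
- **Cut and key step:** The two C–C bonds of the central benzene ring are cut. The aryl ethynyl ether A4 and methyl coumalate A5 would undergo a [4+2] cycloaddition followed by decarboxylative aromatisation. This would give methyl 4-[4-(benzyloxy)-2,6-dimethoxyphenoxy]benzoate A6 with the ester para to oxygen.
- **Merits:** No C–O bond has to be formed at a phenoxide flanked by two methoxy groups. The para regiochemistry of electron-rich dienophiles with A5 is reliable. On this one point the road is stronger than the chosen plan, whose SNAr uses a hindered and deactivated phenoxide.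
- **Weak points:** A4 needs several steps from the phenol and is a sensitive ynol ether. A6 is no more advanced than 4 or 6, which the chosen route reaches in two or three steps. Ring A acetylation and both flavones are still to be made, and the methyl ester of A6 raises the orthogonality problem that the allyl ester solves.
- **Comparison:** This is a reserve for a failed ether synthesis, not a shorter route.

**Alternative 3: carbonyl-directed C–H oxygenation for the pyranone of unit 1.**
- **Cut and key step:** The C8a–O1 bond is cut. The diketone A7, which lacks the ortho hydroxyl, would be treated with Pd(OAc)2 (divalent palladium) and PhI(OAc)2. The aim is palladation of the C8a–H bond ortho to the C4 ketone and C–O coupling with the enol oxygen, to give methyl 4-({2-[4-(benzyloxy)phenyl]-5,7-dimethoxy-4-oxo-4H-chromen-6-yl}oxy)benzoate A8.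
- **Merits:** Ring A needs no hydroxyl at the future C8a, so the aldehyde-to-phenol oxidation and the O-aroylation on that half disappear, saving about two steps. Only one ortho C–H exists, because the other ortho position carries a methoxy group, so the site is unambiguous.
- **Weak points:**
  - A7 is a 1,3-diketone and binds divalent palladium as a stable O,O-chelate, not through the single carbonyl needed for ortho-palladation.
  - The CH2 between the carbonyls is readily oxidised by PhI(OAc)2.
  - The trioxygenated ring A is itself prone to oxidation by hypervalent iodine.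
  - Ketone-directed C–H oxygenation is known for making ortho-oxygenated aryl ketones, but direct closure onto an enol oxygen to a flavone would be a new method at the centre of the route.
  - It solves unit 1 only.
- **Comparison:** The chosen plan pays about two more steps on ring A and in return uses only classical reactions.

Key step: step 9

Assumption: allyl 4-fluorobenzoate 2 is made in one step and not bought, and its primary allyl ester is taken to survive BF3·OEt2 in acetic acid at 85 °C as simple alkyl benzoates do.

## Route

Step 1
Reactants: 1 4-fluorobenzoyl chloride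
Product: 2 allyl 4-fluorobenzoate
Conditions: allyl alcohol, Et3N, DMAP (cat.), CH2Cl2, 0 °C to rt
Reagents that add atoms: allyl alcohol, C=CCO
Why: Acylation of an alcohol by an acid chloride with amine base; nothing else in the molecule can react.

Step 2
Reactants: 3 syringaldehyde; 2 allyl 4-fluorobenzoate
Product: 4 allyl 4-(4-formyl-2,6-dimethoxyphenoxy)benzoate
Conditions: K2CO3, DMSO, 120 °C, N2
Reagents that add atoms: none
Why: Nucleophilic aromatic substitution (SNAr): the potassium phenoxide of 3 adds para to the ester of 2 and fluoride leaves from the Meisenheimer adduct; the aldehyde has no α-hydrogen and carbonate in dry DMSO does not cleave the allyl ester.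

Step 3
Reactants: 4 allyl 4-(4-formyl-2,6-dimethoxyphenoxy)benzoate
Product: 6 allyl 4-(4-hydroxy-2,6-dimethoxyphenoxy)benzoate, via aryl formate 5 (not isolated)
Conditions: mCPBA, CH2Cl2, 0 °C to rt; then Et3N, MeOH, rt
Reagents that add atoms: mCPBA, O=C(OO)c1cccc(Cl)c1
Why: Baeyer–Villiger (Dakin-type) oxidation of an alkoxy-substituted benzaldehyde: the aryl group para to the ether oxygen migrates in the Criegee adduct to give formate 5, which amine-catalysed methanolysis cleaves in minutes without touching the benzoate; the electron-poor allyl alkene is epoxidised much more slowly than the aldehyde is oxidised.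

Step 4
Reactants: 6 allyl 4-(4-hydroxy-2,6-dimethoxyphenoxy)benzoate
Product: 8 allyl 4-(3-acetyl-4-hydroxy-2,6-dimethoxyphenoxy)benzoate, via difluoroboron chelate 7 (not isolated)
Conditions: AcOH, BF3·OEt2, 85 °C; then aq. NaOAc, rt
Reagents that add atoms: acetic acid, CC(=O)O
Why: BF3-mediated Friedel–Crafts C-acetylation of a phenol at the position ortho to the hydroxyl, which is also ortho and para to the two methoxy groups; both such positions are equivalent by symmetry, the first acetyl group deactivates the ring against a second, and the product is held as chelate 7 until aqueous acetate releases it.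

Step 5
Reactants: 8 allyl 4-(3-acetyl-4-hydroxy-2,6-dimethoxyphenoxy)benzoate; 9 4-(benzyloxy)benzoic acid
Product: 10 allyl 4-{3-acetyl-4-[4-(benzyloxy)benzoyloxy]-2,6-dimethoxyphenoxy}benzoate
Conditions: EDC·HCl, DMAP, CH2Cl2, rt
Reagents that add atoms: none
Why: Steglich esterification: the acylpyridinium ion formed from 9 acylates the hydrogen-bonded ortho-hydroxyl, the standard way of preparing Baker–Venkataraman substrates; 8 has only this one hydroxyl.

Step 6
Reactants: 10 allyl 4-{3-acetyl-4-[4-(benzyloxy)benzoyloxy]-2,6-dimethoxyphenoxy}benzoate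
Product: 11 4-{3-acetyl-4-[4-(benzyloxy)benzoyloxy]-2,6-dimethoxyphenoxy}benzoic acid
Conditions: Pd(PPh3)4 (5 mol %), 4-MeC6H4SO2Na, THF–H2O, rt; then 1 M HCl
Reagents that add atoms: none
Why: Tsuji–Trost deallylation: zerovalent palladium ionises the allyl ester to a π-allyl complex that the sulfinate captures as a sulfone; the medium is neutral and non-nucleophilic toward carbonyl groups, so the aryl ester, the ketone and the benzyl ether remain.

Step 7
Reactants: 12 2',4',6'-trihydroxyacetophenone (phloroacetophenone)
Product: 13 1-[2,4-bis(benzyloxy)-6-hydroxyphenyl]ethanone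
Conditions: BnBr (2.1 equiv), K2CO3, DMF, 0 °C to rt
Reagents that add atoms: benzyl bromide, BrCc1ccccc1
Why: Williamson etherification: the para hydroxyl and one ortho hydroxyl are alkylated, and the last hydroxyl is deactivated by its hydrogen bond to the ketone and stays free under a limited charge of benzyl bromide.

Step 8
Reactants: 11 4-{3-acetyl-4-[4-(benzyloxy)benzoyloxy]-2,6-dimethoxyphenoxy}benzoic acid; 13 1-[2,4-bis(benzyloxy)-6-hydroxyphenyl]ethanone
Product: 14 2-acetyl-3,5-bis(benzyloxy)phenyl 4-{3-acetyl-4-[4-(benzyloxy)benzoyloxy]-2,6-dimethoxyphenoxy}benzoate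
Conditions: EDC·HCl, DMAP, CH2Cl2, rt
Reagents that add atoms: none
Why: Steglich esterification of the only free acid with the only free phenol; mild, near-neutral conditions leave the existing aryl ester and both acetyl groups alone.

Step 9
Reactants: 14 2-acetyl-3,5-bis(benzyloxy)phenyl 4-{3-acetyl-4-[4-(benzyloxy)benzoyloxy]-2,6-dimethoxyphenoxy}benzoate
Product: 15 1-[4-(benzyloxy)phenyl]-3-{3-[4-(3-[2,4-bis(benzyloxy)-6-hydroxyphenyl]-3-oxopropanoyl)phenoxy]-6-hydroxy-2,4-dimethoxyphenyl}propane-1,3-dione
Conditions: KOH (powdered, 8 equiv), pyridine, 50 °C; then cold 1 M HCl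
Reagents that add atoms: none
Why: Hydroxide in pyridine deprotonates each acetyl group, and each enolate carbon attacks the carbonyl of the aryl ester on the neighbouring ring oxygen through a six-membered cyclic transition state. Each tetrahedral intermediate collapses to a phenoxide and a 1,3-diketone, which is deprotonated at once; this acid–base step makes both shifts irreversible and is why well over four equivalents of base are used. The closest known reaction type is the Baker–Venkataraman rearrangement, an intramolecular Claisen condensation, run here at both ends of one molecule, and each half has direct analogy in 2-aroyloxy-4,6-dialkoxyacetophenones and 6-aroyloxy-2,3,4-trialkoxyacetophenones. The step forms C2–C3 and C2''–C3'', closes no ring and creates no stereocenter. The selectivity needed is that each enolate takes the ester beside it and that hydroxide does not cleave an ester first. The first is secured by proximity, a six-membered transition state against a bimolecular or macrocyclic one; the second by dry powdered KOH in dry pyridine, where hydroxide acts as a base and is poorly solvated as a nucleophile. Both diketones stay as enolates, protected from retro-Claisen cleavage, until the cold acidic quench.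

Step 10
Reactants: 15 the bis(1,3-diketone) of step 9
Product: 16 6-{4-[5,7-bis(benzyloxy)-4-oxo-4H-chromen-2-yl]phenoxy}-2-[4-(benzyloxy)phenyl]-5,7-dimethoxy-4H-chromen-4-one
Conditions: p-TsOH·H2O (cat.), toluene, 90 °C
Reagents that add atoms: none
Why: Acid-catalysed cyclodehydration of ortho-hydroxyaryl 1,3-diketones, the second stage of the Baker–Venkataraman flavone synthesis: each free phenol adds to the distal carbonyl (6-exo-trig) and water is lost; each half has one free hydroxyl, so each pyranone can form in one sense only, and the non-nucleophilic medium spares the benzyl ethers.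

Step 11
Reactants: 16 6-{4-[5,7-bis(benzyloxy)-4-oxo-4H-chromen-2-yl]phenoxy}-2-[4-(benzyloxy)phenyl]-5,7-dimethoxy-4H-chromen-4-one
Product: 17 isocryptomerin, 6-[4-(5,7-dihydroxy-4-oxo-4H-chromen-2-yl)phenoxy]-5-hydroxy-2-(4-hydroxyphenyl)-7-methoxy-4H-chromen-4-one
Conditions: BCl3 (excess), C6HMe5, CH2Cl2, −78 °C to rt; then MeOH
Reagents that add atoms: none
Why: Lewis-acid ether cleavage: BCl3 removes the three aryl benzyl ethers at low temperature with pentamethylbenzene as a non-basic trap for benzyl cations, and on warming cleaves the 5-methoxy group through its six-membered boron chelate with the C4 carbonyl; the 7-methoxy group has no such chelation and the diaryl ether is inert.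

## Compound list

1 | 4-fluorobenzoyl chloride | O=C(Cl)c1ccc(F)cc1 | starting material
2 | allyl 4-fluorobenzoate | C=CCOC(=O)c1ccc(F)cc1 | intermediate
3 | syringaldehyde (4-hydroxy-3,5-dimethoxybenzaldehyde) | COc1cc(C=O)cc(OC)c1O | starting material
4 | allyl 4-(4-formyl-2,6-dimethoxyphenoxy)benzoate | C=CCOC(=O)c1ccc(Oc2c(OC)cc(C=O)cc2OC)cc1 | intermediate
5 | allyl 4-[4-(formyloxy)-2,6-dimethoxyphenoxy]benzoate | C=CCOC(=O)c1ccc(Oc2c(OC)cc(OC=O)cc2OC)cc1 | intermediate
6 | allyl 4-(4-hydroxy-2,6-dimethoxyphenoxy)benzoate | C=CCOC(=O)c1ccc(Oc2c(OC)cc(O)cc2OC)cc1 | intermediate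
7 | difluoroboron chelate of 8, allyl 4-[(2,2-difluoro-5,7-dimethoxy-4-methyl-1,3,2-benzodioxaborinin-6-yl)oxy]benzoate (phenolic O–B bond, acetyl O→B dative bond) | CC1=[O+][B-](F)(F)Oc2cc(OC)c(Oc3ccc(cc3)C(=O)OCC=C)c(OC)c12 | intermediate
8 | allyl 4-(3-acetyl-4-hydroxy-2,6-dimethoxyphenoxy)benzoate | C=CCOC(=O)c1ccc(Oc2c(OC)cc(O)c(C(C)=O)c2OC)cc1 | intermediate
9 | 4-(benzyloxy)benzoic acid | OC(=O)c1ccc(OCc2ccccc2)cc1 | starting material
10 | allyl 4-{3-acetyl-4-[4-(benzyloxy)benzoyloxy]-2,6-dimethoxyphenoxy}benzoate | C=CCOC(=O)c1ccc(Oc2c(OC)cc(OC(=O)c3ccc(OCc4ccccc4)cc3)c(C(C)=O)c2OC)cc1 | intermediate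
11 | 4-{3-acetyl-4-[4-(benzyloxy)benzoyloxy]-2,6-dimethoxyphenoxy}benzoic acid | OC(=O)c1ccc(Oc2c(OC)cc(OC(=O)c3ccc(OCc4ccccc4)cc3)c(C(C)=O)c2OC)cc1 | intermediate
12 | 2',4',6'-trihydroxyacetophenone (phloroacetophenone) | CC(=O)c1c(O)cc(O)cc1O | starting material
13 | 1-[2,4-bis(benzyloxy)-6-hydroxyphenyl]ethanone | CC(=O)c1c(O)cc(OCc2ccccc2)cc1OCc1ccccc1 | intermediate
14 | 2-acetyl-3,5-bis(benzyloxy)phenyl 4-{3-acetyl-4-[4-(benzyloxy)benzoyloxy]-2,6-dimethoxyphenoxy}benzoate | CC(=O)c1c(OC(=O)c2ccc(OCc3ccccc3)cc2)cc(OC)c(Oc2ccc(C(=O)Oc3cc(OCc4ccccc4)cc(OCc4ccccc4)c3C(C)=O)cc2)c1OC | intermediate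
15 | 1-[4-(benzyloxy)phenyl]-3-{3-[4-(3-[2,4-bis(benzyloxy)-6-hydroxyphenyl]-3-oxopropanoyl)phenoxy]-6-hydroxy-2,4-dimethoxyphenyl}propane-1,3-dione | COc1cc(O)c(C(=O)CC(=O)c2ccc(OCc3ccccc3)cc2)c(OC)c1Oc1ccc(C(=O)CC(=O)c2c(O)cc(OCc3ccccc3)cc2OCc2ccccc2)cc1 | intermediate
16 | 6-{4-[5,7-bis(benzyloxy)-4-oxo-4H-chromen-2-yl]phenoxy}-2-[4-(benzyloxy)phenyl]-5,7-dimethoxy-4H-chromen-4-one | COc1cc2oc(-c3ccc(OCc4ccccc4)cc3)cc(=O)c2c(OC)c1Oc1ccc(-c2cc(=O)c3c(OCc4ccccc4)cc(OCc4ccccc4)cc3o2)cc1 | intermediate
17 | isocryptomerin | COc1cc2oc(-c3ccc(O)cc3)cc(=O)c2c(O)c1Oc1ccc(-c2cc(=O)c3c(O)cc(O)cc3o2)cc1 | target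

## Step count and risk

Total: 11 steps. Longest linear sequence: 10 steps (steps 1, 2, 3, 4, 5, 6, 8, 9, 10, 11, from 1 to 17). Step 7 is a one-step branch.

**Step 9 (key step).** Saponification of one or both aryl esters may compete with enolate acylation. The second shift may also lag behind the first, because the ring A acetyl group is flanked by two ortho substituents and its enolate is twisted. The fallback runs the two shifts one after the other and sets out from 10:
- A lithium amide base (LiHMDS, THF, −78 to −20 °C) performs the single acyl shift to allyl 4-(3-{3-[4-(benzyloxy)phenyl]-3-oxopropanoyl}-4-hydroxy-2,6-dimethoxyphenoxy)benzoate F1.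
- Acid-catalysed cyclodehydration gives allyl 4-({2-[4-(benzyloxy)phenyl]-5,7-dimethoxy-4-oxo-4H-chromen-6-yl}oxy)benzoate F2.
- Deallylation as in step 6 gives 4-({2-[4-(benzyloxy)phenyl]-5,7-dimethoxy-4-oxo-4H-chromen-6-yl}oxy)benzoic acid F3.
- Esterification with 13 as in step 8 gives 2-acetyl-3,5-bis(benzyloxy)phenyl 4-({2-[4-(benzyloxy)phenyl]-5,7-dimethoxy-4-oxo-4H-chromen-6-yl}oxy)benzoate F4.
- A single Baker–Venkataraman shift gives 1-[2,4-bis(benzyloxy)-6-hydroxyphenyl]-3-[4-({2-[4-(benzyloxy)phenyl]-5,7-dimethoxy-4-oxo-4H-chromen-6-yl}oxy)phenyl]propane-1,3-dione F5.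
- Cyclodehydration of F5 returns to the route at 16.

**Step 2.** The substitution may be slow, because the phenoxide is both hindered and deactivated by its para aldehyde and a benzoate ester activates fluoride only moderately. Long heating would invite allyl transfer from the ester to the phenoxide. The fallback sets out from 3 and replaces SNAr by a copper-catalysed Ullmann ether synthesis. The partner is allyl 4-iodobenzoate F6, made from 4-iodobenzoyl chloride in the manner of step 1. The coupling uses CuI (monovalent copper), picolinic acid and K3PO4 in DMSO at 90 °C and returns to the route at 4.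

**Step 3.** Hydride migration may compete with aryl migration in the Criegee adduct and divert material to the carboxylic acid, because a twisted aryloxy group donates less than a methoxy group. Slow epoxidation of the allyl group is a second loss on long exposure. The fallback moves the oxidation to the free para-hydroxybenzaldehyde, where it is a true Dakin reaction, and sets out from 3:
- Alkaline H2O2 gives 2,6-dimethoxybenzene-1,4-diol F7.
- AcOH and BF3·OEt2 acetylate F7 ortho to the unhindered hydroxyl to give 1-(3,6-dihydroxy-2,4-dimethoxyphenyl)ethanone F8.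
- SNAr of the non-chelated hydroxyl of F8 with 2 (K2CO3, DMSO, strictly under N2) returns to the route at 8.

This fallback also bypasses step 4. Its weak point is the site selectivity of the arylation, which rests on the chelated hydroxyl being the poorer nucleophile.

**Step 4.** Acidolysis of the allyl ester, or addition of acetic acid to its alkene, may occur under hot BF3·OEt2 in AcOH. Incomplete release of the phenol from its boron chelate is a lesser concern. The fallback accepts the loss of the ester and sets out from 6. After the acetylation the crude product is saponified (LiOH, THF–H2O) to 4-(3-acetyl-4-hydroxy-2,6-dimethoxyphenoxy)benzoic acid F9. The carboxylate alone is then re-alkylated with allyl bromide and KHCO3 in DMF, where the chelated phenol is not alkylated. This returns to the route at 8.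

**Step 11.** Liberated benzyl cations may benzylate the electron-rich phloroglucinol ring if trapping is incomplete. Cleavage of the 5-methoxy group may stall at low temperature, or demethylation may spread to C7 on long exposure at room temperature. The fallback separates the two tasks and sets out from 16. Hydrogenolysis (H2, Pd/C, THF–EtOAc) gives 6-[4-(5,7-dihydroxy-4-oxo-4H-chromen-2-yl)phenoxy]-2-(4-hydroxyphenyl)-5,7-dimethoxy-4H-chromen-4-one F10. A limited charge of BCl3 in CH2Cl2 at 0 °C then removes only the chelated 5-methyl group and returns to the route at 17.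

## Further compounds

F1 | step 9 | allyl 4-(3-{3-[4-(benzyloxy)phenyl]-3-oxopropanoyl}-4-hydroxy-2,6-dimethoxyphenoxy)benzoate | C=CCOC(=O)c1ccc(Oc2c(OC)cc(O)c(C(=O)CC(=O)c3ccc(OCc4ccccc4)cc3)c2OC)cc1
F2 | step 9 | allyl 4-({2-[4-(benzyloxy)phenyl]-5,7-dimethoxy-4-oxo-4H-chromen-6-yl}oxy)benzoate | C=CCOC(=O)c1ccc(Oc2c(OC)cc3oc(-c4ccc(OCc5ccccc5)cc4)cc(=O)c3c2OC)cc1
F3 | step 9 | 4-({2-[4-(benzyloxy)phenyl]-5,7-dimethoxy-4-oxo-4H-chromen-6-yl}oxy)benzoic acid | OC(=O)c1ccc(Oc2c(OC)cc3oc(-c4ccc(OCc5ccccc5)cc4)cc(=O)c3c2OC)cc1
F4 | step 9 | 2-acetyl-3,5-bis(benzyloxy)phenyl 4-({2-[4-(benzyloxy)phenyl]-5,7-dimethoxy-4-oxo-4H-chromen-6-yl}oxy)benzoate | CC(=O)c1c(OCc2ccccc2)cc(OCc2ccccc2)cc1OC(=O)c1ccc(Oc2c(OC)cc3oc(-c4ccc(OCc5ccccc5)cc4)cc(=O)c3c2OC)cc1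
F5 | step 9 | 1-[2,4-bis(benzyloxy)-6-hydroxyphenyl]-3-[4-({2-[4-(benzyloxy)phenyl]-5,7-dimethoxy-4-oxo-4H-chromen-6-yl}oxy)phenyl]propane-1,3-dione | O=C(CC(=O)c1c(O)cc(OCc2ccccc2)cc1OCc1ccccc1)c1ccc(Oc2c(OC)cc3oc(-c4ccc(OCc5ccccc5)cc4)cc(=O)c3c2OC)cc1
F6 | step 2 | allyl 4-iodobenzoate | C=CCOC(=O)c1ccc(I)cc1
F7 | step 3 | 2,6-dimethoxybenzene-1,4-diol | COc1cc(O)cc(OC)c1O
F8 | step 3 | 1-(3,6-dihydroxy-2,4-dimethoxyphenyl)ethanone | CC(=O)c1c(O)cc(OC)c(O)c1OC
F9 | step 4 | 4-(3-acetyl-4-hydroxy-2,6-dimethoxyphenoxy)benzoic acid | CC(=O)c1c(O)cc(OC)c(Oc2ccc(C(=O)O)cc2)c1OC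
F10 | step 11 | 6-[4-(5,7-dihydroxy-4-oxo-4H-chromen-2-yl)phenoxy]-2-(4-hydroxyphenyl)-5,7-dimethoxy-4H-chromen-4-one | COc1cc2oc(-c3ccc(O)cc3)cc(=O)c2c(OC)c1Oc1ccc(-c2cc(=O)c3c(O)cc(O)cc3o2)cc1
A1 | alternative 1 | phloroglucinol | Oc1cc(O)cc(O)c1
A2 | alternative 1 | ethyl 3-[4-({2-[4-(benzyloxy)phenyl]-5,7-dimethoxy-4-oxo-4H-chromen-6-yl}oxy)phenyl]-3-oxopropanoate | CCOC(=O)CC(=O)c1ccc(Oc2c(OC)cc3oc(-c4ccc(OCc5ccccc5)cc4)cc(=O)c3c2OC)cc1
A3 | alternative 1 | 4'-O-benzyl-5-O-methylisocryptomerin | COc1cc2oc(-c3ccc(OCc4ccccc4)cc3)cc(=O)c2c(OC)c1Oc1ccc(-c2cc(=O)c3c(O)cc(O)cc3o2)cc1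
A4 | alternative 2 | 5-(benzyloxy)-2-(ethynyloxy)-1,3-dimethoxybenzene | C#COc1c(OC)cc(OCc2ccccc2)cc1OC
A5 | alternative 2 | methyl coumalate (methyl 2-oxo-2H-pyran-5-carboxylate) | COC(=O)c1ccc(=O)oc1
A6 | alternative 2 | methyl 4-[4-(benzyloxy)-2,6-dimethoxyphenoxy]benzoate | COC(=O)c1ccc(Oc2c(OC)cc(OCc3ccccc3)cc2OC)cc1
A7 | alternative 3 | methyl 4-(3-{3-[4-(benzyloxy)phenyl]-3-oxopropanoyl}-2,6-dimethoxyphenoxy)benzoate | COC(=O)c1ccc(Oc2c(OC)ccc(C(=O)CC(=O)c3ccc(OCc4ccccc4)cc3)c2OC)cc1
A8 | alternative 3 | methyl 4-({2-[4-(benzyloxy)phenyl]-5,7-dimethoxy-4-oxo-4H-chromen-6-yl}oxy)benzoate | COC(=O)c1ccc(Oc2c(OC)cc3oc(-c4ccc(OCc5ccccc5)cc4)cc(=O)c3c2OC)cc1
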